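All runs come from a simulation with constants of no real substance.

Start from Z and E, your two products, and turn the question round: what would have to be true for the flask to leave one part of D in 100?

the same everywhere: G 0.105 M
- gamma: D 0.067 M (fed, over 25 min); run made earlier; the fed solution adds 0.25 times the starting volume
- epsilon: D 0.15 M (fed, over 25 min); run made earlier; the fed solution adds 0.25 times the starting volume
- flask: D 0.10 M (fed, over 25 min); the fed solution adds 0.25 times the starting volume; time 30 h

| run | time / h | D / % | Z / % | E / % |
|---|---|---|---|---|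
| gamma | 1.50 | 37.6 | 7.1 | 49.6 |
| gamma | 5.00 | 37.7 | 6.6 | 48.9 |
| gamma | 8.00 | 38.0 | 6.2 | 49.0 |
| gamma | 12.0 | 38.1 | 7.5 | 50.1 |
| gamma | 20.0 | 37.2 | 6.8 | 48.9 |
| gamma | 25.0 | 37.0 | 6.2 | 49.5 |
| epsilon | 4.00 | 53.2 | 5.2 | 37.1 |
| epsilon | 8.00 | 53.0 | 5.1 | 37.6 |
| epsilon | 12.0 | 52.7 | 5.1 | 38.1 |
| epsilon | 15.0 | 53.1 | 4.5 | 36.8 |
| epsilon | 20.0 | 53.5 | 5.6 | 36.7 |
| epsilon | 25.0 | 52.7 | 4.9 | 36.5 |

(readings scatter by 0.5 percentage points)

- charges are per starting volume, the dose included; the dosed solution carries all of it
- the numbers in the tables scatter with a standard deviation of 0.5 percentage points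

* conversion of D at 30 h
* amount of Z at 30 h, in percent of the D charged
* amount of E at 30 h, in percent of the D charged

The charge doesn't forbid it, since G at 0.105 M is more than D at 0.10 M. Nor is the gamma run still moving: its D shifted by 0.6 points between 1.50 h and 25.0 h, against a scatter of 0.5 points. So freeze what stays constant. I assume D and G are consumed one to one, and I form consumed D over D left times G left, as real concentrations in the fed volume:

gamma, at 8.00 h: 32.1 L mol⁻¹

epsilon, at 8.00 h: 32.1 L mol⁻¹

Two different charges of D read the same value. Their mean, 32.1 L mol⁻¹, is the plateau quotient, an apparent equilibrium constant over the products together. Leaving one part in 100 would need 20600 L mol⁻¹, a factor of 642 above it.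

Solved for the flask, my reckoning runs:

consumed D, per starting volume: 0.0558 M

conversion: 55.8%

E, at the runs' share of consumed D: 44.4%

Z, likewise: 5.82%

The forecast, reckoned on its own figures per starting volume, gives 56% conversion, 6% Z and 44.2% E, so its Z and E differ slightly from mine: “It looks like an equilibrium instead.”

The flask gives 56.4% conversion, 6.11% Z and 44.1% E.

    D + G ⇌ Z (K = 3.60 L mol⁻¹, k = 12.0 L mol⁻¹ min⁻¹)
    D + G ⇌ E (K = 26.0 L mol⁻¹, k = 4.00 L mol⁻¹ min⁻¹)
    Z ⇌ L (K = 1.00, k = 0.0600 min⁻¹)

The flask stops there in part because Z runs back to D + G and L runs back to Z: the run without the first back reaction reaches a conversion of 100%, and the run without the second a conversion of 97.3%. The flask also holds L, 6.11% at 30.0 h, which the plateau quotient takes in as consumed D, and its final state reads 33.2 L mol⁻¹. For a neighbour flask charged with 0.18 M of G, the quotient 32.1 L mol⁻¹ gives 73.3% conversion, and that neighbour reaches 73.8%, with 57.8% E.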